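The locants used are: the half with the tertiary alcohol is Ar–C7′H(O)–C8′(OH)–C9′H2–O, the other half is Ar–C7H(O)–C8H–C9H2–O. The bicycle is disconnected at the bridgehead bond C8–C8′ and at the ether bond from the C9′ oxygen to benzylic C7, both in the tetrahydrofuran ring O–C7–C8–C8′–C9′. C8′, a carbinol between two oxygenated carbons, is read as a ketone; C7=C8 as an (E)-cinnamyl ether whose para-oxygenated aryl group stabilises charge at C7. One Lewis acid Prins cyclization of this acyclic keto ether, terminated by the C9′ oxygen, closes both rings and sets three stereocentres from the single C7′ centre, itself set by Sharpless epoxidation and invertive epoxide opening.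

Key step: step 7

Remark: the 4-silyloxy-3,5-dimethoxyphenyl group is assumed to be donating enough to sustain the C7 cation in step 7, yet not so donating that the benzylic epoxide carbon in step 5 reacts through a free cation; methyl sinapate is taken as the commercial starting material.

Step 1
Reactants: 1 methyl sinapate
Product: 2 methyl (E)-3-[4-(tert-butyldimethylsilyloxy)-3,5-dimethoxyphenyl]prop-2-enoate
Conditions: TBSCl, imidazole, DMF, rt
Reagents that add atoms: tert-butyldimethylsilyl chloride (TBSCl), CC(C)(C)[Si](C)(C)Cl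
Why: Silyl ether formation on the phenol masks the acidic OH for the hydride and Lewis acid steps and is removed only at the end.

Step 2
Reactants: 2 methyl (E)-3-[4-(tert-butyldimethylsilyloxy)-3,5-dimethoxyphenyl]prop-2-enoate
Product: 3 (E)-3-[4-(tert-butyldimethylsilyloxy)-3,5-dimethoxyphenyl]prop-2-en-1-ol
Conditions: i-Bu2AlH (2.5 equiv), CH2Cl2, −78 °C; aq. potassium sodium tartrate work-up
Reagents that add atoms: none
Why: 1,2-Reduction of the unsaturated ester by i-Bu2AlH at low temperature should give the allylic alcohol without touching the aryl silyl ether or the E alkene.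

Step 3
Reactants: 3 (E)-3-[4-(tert-butyldimethylsilyloxy)-3,5-dimethoxyphenyl]prop-2-en-1-ol
Product: 4 [(2S,3S)-3-[4-(tert-butyldimethylsilyloxy)-3,5-dimethoxyphenyl]oxiran-2-yl]methanol
Conditions: Ti(OiPr)4 (10 mol %), L-(+)-diethyl tartrate (12 mol %), t-BuOOH, 4 Å molecular sieves, CH2Cl2, −20 °C
Reagents that add atoms: tert-butyl hydroperoxide, CC(C)(C)OO
Why: Sharpless asymmetric epoxidation with L-(+)-diethyl tartrate delivers oxygen to the alkene face that gives the (2S,3S)-epoxy alcohol, fixing the configuration that becomes C7′.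

Step 4
Reactants: 4 [(2S,3S)-3-[4-(tert-butyldimethylsilyloxy)-3,5-dimethoxyphenyl]oxiran-2-yl]methanol
Product: 5 tert-butyl{[(2S,3S)-3-[4-(tert-butyldimethylsilyloxy)-3,5-dimethoxyphenyl]oxiran-2-yl]methoxy}dimethylsilane
Conditions: TBSCl, imidazole, CH2Cl2, 0 °C
Reagents that add atoms: tert-butyldimethylsilyl chloride (TBSCl), CC(C)(C)[Si](C)(C)Cl
Why: Silyl ether formation on the primary alcohol ensures that after epoxide opening only the C8′ hydroxyl is free, and gives the C9′ oxygen a group it can shed in step 7.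

Step 5
Reactants: 5 tert-butyl{[(2S,3S)-3-[4-(tert-butyldimethylsilyloxy)-3,5-dimethoxyphenyl]oxiran-2-yl]methoxy}dimethylsilane; 3 (E)-3-[4-(tert-butyldimethylsilyloxy)-3,5-dimethoxyphenyl]prop-2-en-1-ol
Product: 6 (2S,3R)-1-(tert-butyldimethylsilyloxy)-3-[4-(tert-butyldimethylsilyloxy)-3,5-dimethoxyphenyl]-3-{[(E)-3-[4-(tert-butyldimethylsilyloxy)-3,5-dimethoxyphenyl]prop-2-en-1-yl]oxy}propan-2-ol
Conditions: BF3·OEt2 (10 mol %), CH2Cl2, −40 to −20 °C, epoxide added slowly to the alcohol
Reagents that add atoms: none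
Why: Lewis acid-catalysed epoxide alcoholysis, an addition that joins the two reactants with nothing lost, should occur at the benzylic carbon by backside attack (inversion), turning C3 (S) into the (R)-configured C7′ ether and leaving the C2 carbinol as the only free hydroxyl.

Step 6
Reactants: 6 (2S,3R)-1-(tert-butyldimethylsilyloxy)-3-[4-(tert-butyldimethylsilyloxy)-3,5-dimethoxyphenyl]-3-{[(E)-3-[4-(tert-butyldimethylsilyloxy)-3,5-dimethoxyphenyl]prop-2-en-1-yl]oxy}propan-2-ol
Product: 7 (1R)-3-(tert-butyldimethylsilyloxy)-1-[4-(tert-butyldimethylsilyloxy)-3,5-dimethoxyphenyl]-1-{[(E)-3-[4-(tert-butyldimethylsilyloxy)-3,5-dimethoxyphenyl]prop-2-en-1-yl]oxy}propan-2-one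
Conditions: Dess–Martin periodinane, CH2Cl2, 0 °C to rt
Reagents that add atoms: none
Why: Dess–Martin oxidation of the secondary alcohol under near-neutral conditions should give the α,α′-dioxygenated ketone without epimerising the adjacent benzylic C7′ or touching the alkene.

Step 7
Reactants: 7 (1R)-3-(tert-butyldimethylsilyloxy)-1-[4-(tert-butyldimethylsilyloxy)-3,5-dimethoxyphenyl]-1-{[(E)-3-[4-(tert-butyldimethylsilyloxy)-3,5-dimethoxyphenyl]prop-2-en-1-yl]oxy}propan-2-one
Product: 10 (1S,2R,5R,6S)-2,6-bis[4-(tert-butyldimethylsilyloxy)-3,5-dimethoxyphenyl]-3,7-dioxabicyclo[3.3.0]octan-1-ol, via benzylic cation 8 (not isolated), via silyloxonium ion 9 (not isolated)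
Conditions: BF3·OEt2 (1.5 equiv), CH2Cl2, −78 to −40 °C; then aq. NaHCO3
Reagents that add atoms: none
Why: BF3 binds the C8′ ketone (made electrophilic by its two α-oxygens) and the (E)-alkene attacks through C8 in a Prins cyclization (5-exo-trig with respect to the carbonyl) that closes the tetrahydrofuran C8′–C7′–O–C9–C8 and leaves benzylic cation 8, stabilised by the para-silyloxy aryl group; the C9′ silyl ether oxygen then captures C7 (5-exo-trig cation capture) to give oxonium 9, which loses its silyl group to fluoride and so completes the second tetrahydrofuran. The closest known reaction type is the Lewis acid-mediated Prins cyclization terminated by an internal oxygen nucleophile, with the same ketone–alkene pairing as in Lewis acid-promoted alkene additions to α-alkoxy ketones. C8′ is controlled by C7′: the tether oxygen must lie near the attack trajectory, the C7′ aryl group avoids the C9′ arm (on whose side BF3 sits) and C8 adds to the Re face of the ketone, which places that aryl trans to C9′ (exo). C8 is controlled by the ring fusion, since only the adduct with C9′ and C7 cis can close and the bicycle must be cis-fused; C7 is controlled by the E geometry and least-motion capture, which put its aryl group on the convex face. The step needs capture of C7 by the C9′ oxygen rather than by the C8′ oxygen, and no ionisation of the two ether bonds; the five- versus four-membered closure, the low temperature and the deactivating ketone next to both ether oxygens should secure this.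

Step 8
Reactants: 10 (1S,2R,5R,6S)-2,6-bis[4-(tert-butyldimethylsilyloxy)-3,5-dimethoxyphenyl]-3,7-dioxabicyclo[3.3.0]octan-1-ol
Product: 11 8-hydroxysyringaresinol, (1S,2R,5R,6S)-2,6-bis(4-hydroxy-3,5-dimethoxyphenyl)-3,7-dioxabicyclo[3.3.0]octan-1-ol
Conditions: Bu4NF (2.5 equiv), AcOH (2.5 equiv), THF, 0 °C
Reagents that add atoms: none
Why: Fluoride-mediated desilylation of the two aryl silyl ethers, buffered with acetic acid so that the liberated para-hydroxybenzylic ethers are not opened through phenolate-derived quinone methides, should leave all four stereocentres untouched.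

Compound list
1 | methyl sinapate, methyl (E)-3-(4-hydroxy-3,5-dimethoxyphenyl)prop-2-enoate | COC(=O)/C=C/c1cc(OC)c(O)c(OC)c1 | starting material
2 | methyl (E)-3-[4-(tert-butyldimethylsilyloxy)-3,5-dimethoxyphenyl]prop-2-enoate | COC(=O)/C=C/c1cc(OC)c(O[Si](C)(C)C(C)(C)C)c(OC)c1 | intermediate
3 | (E)-3-[4-(tert-butyldimethylsilyloxy)-3,5-dimethoxyphenyl]prop-2-en-1-ol | OC/C=C/c1cc(OC)c(O[Si](C)(C)C(C)(C)C)c(OC)c1 | intermediate
4 | [(2S,3S)-3-[4-(tert-butyldimethylsilyloxy)-3,5-dimethoxyphenyl]oxiran-2-yl]methanol | OC[C@@H]1O[C@H]1c1cc(OC)c(O[Si](C)(C)C(C)(C)C)c(OC)c1 | intermediate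
5 | tert-butyl{[(2S,3S)-3-[4-(tert-butyldimethylsilyloxy)-3,5-dimethoxyphenyl]oxiran-2-yl]methoxy}dimethylsilane | CC(C)(C)[Si](C)(C)OC[C@@H]1O[C@H]1c1cc(OC)c(O[Si](C)(C)C(C)(C)C)c(OC)c1 | intermediate
6 | (2S,3R)-1-(tert-butyldimethylsilyloxy)-3-[4-(tert-butyldimethylsilyloxy)-3,5-dimethoxyphenyl]-3-{[(E)-3-[4-(tert-butyldimethylsilyloxy)-3,5-dimethoxyphenyl]prop-2-en-1-yl]oxy}propan-2-ol | CC(C)(C)[Si](C)(C)OC[C@H](O)[C@H](OC/C=C/c1cc(OC)c(O[Si](C)(C)C(C)(C)C)c(OC)c1)c1cc(OC)c(O[Si](C)(C)C(C)(C)C)c(OC)c1 | intermediate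
7 | (1R)-3-(tert-butyldimethylsilyloxy)-1-[4-(tert-butyldimethylsilyloxy)-3,5-dimethoxyphenyl]-1-{[(E)-3-[4-(tert-butyldimethylsilyloxy)-3,5-dimethoxyphenyl]prop-2-en-1-yl]oxy}propan-2-one | CC(C)(C)[Si](C)(C)OCC(=O)[C@H](OC/C=C/c1cc(OC)c(O[Si](C)(C)C(C)(C)C)c(OC)c1)c1cc(OC)c(O[Si](C)(C)C(C)(C)C)c(OC)c1 | intermediate
8 | benzylic cation: monocyclic tetrahydrofuran with the C8′ oxygen bound to BF3 and the positive charge on exocyclic C7 (zwitterion, not isolated) | F[B-](F)(F)O[C@@]1(CO[Si](C)(C)C(C)(C)C)[C@@H](c2cc(OC)c(O[Si](C)(C)C(C)(C)C)c(OC)c2)OC[C@@H]1[CH+]c3cc(OC)c(O[Si](C)(C)C(C)(C)C)c(OC)c3 | intermediate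
9 | silyloxonium ion: the bicycle with the silyl group still on the ring oxygen next to C9′ and BF3 on the C8′ oxygen (zwitterion, not isolated) | COc1cc([C@H]2[O+]([Si](C)(C)C(C)(C)C)C[C@]3(O[B-](F)(F)F)[C@@H](c4cc(OC)c(O[Si](C)(C)C(C)(C)C)c(OC)c4)OC[C@H]23)cc(OC)c1O[Si](C)(C)C(C)(C)C | intermediate
10 | (1S,2R,5R,6S)-2,6-bis[4-(tert-butyldimethylsilyloxy)-3,5-dimethoxyphenyl]-3,7-dioxabicyclo[3.3.0]octan-1-ol | COc1cc([C@H]2OC[C@]3(O)[C@@H](c4cc(OC)c(O[Si](C)(C)C(C)(C)C)c(OC)c4)OC[C@H]23)cc(OC)c1O[Si](C)(C)C(C)(C)C | intermediate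
11 | 8-hydroxysyringaresinol, (1S,2R,5R,6S)-2,6-bis(4-hydroxy-3,5-dimethoxyphenyl)-3,7-dioxabicyclo[3.3.0]octan-1-ol | COc1cc([C@H]2OC[C@]3(O)[C@@H](c4cc(OC)c(O)c(OC)c4)OC[C@H]23)cc(OC)c1O | target

Total step count: 8. Longest linear sequence: 8 steps (1 → 2 → 3 → 4 → 5 → 6 → 7 → 10 → 11; compound 3 re-enters in step 5).

Steps most likely to fail

Step 7. The C7 cation may be captured by the BF3-bound C8′ oxygen (oxetane formation followed by fragmentation), the cinnamyl ether may ionise before the C–C bond forms, or the alkene may add to the wrong ketone face relative to C7′. The fallback sets out from 7 and comes back at 11, replacing steps 7 and 8. It trades kinetic cation capture for a reversible quinone methide manifold. All three silyl groups are removed first (HF·pyridine, THF, 0 °C to rt) to give the free bis-phenol hydroxy ketone F1. A catalytic Brønsted acid ((PhO)2P(O)OH, CH2Cl2/(CF3)2CHOH, 0 °C to rt) should then let the para-hydroxystyrene act as a vinylogous enol. Aldol-type addition of C8 to the ketone is reversible and gives a neutral para-quinone methide at C7. Only the adduct whose C9′ hydroxyl can add to it (oxa-1,6-addition, the closure known from the oxidative dimerisation of sinapyl alcohol) is drained off, to the target 11.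

Step 5. The Lewis acid may ionise the electron-rich allylic alcohol 3 (self-condensation), the benzylic carbon may open through a free cation with loss of configurational integrity, or the epoxide may rearrange by hydride shift. The fallback sets out from 5 and comes back at 6. The epoxide is opened with allyl alcohol as solvent (BF3·OEt2 cat., −20 °C), where the large excess of a robust nucleophile should enforce backside attack, to give the allyl ether F2. Commercial 2,6-dimethoxy-4-vinylphenol is silylated (TBSCl, imidazole) to the styrene F3. Cross-metathesis of F2 with excess F3 (second-generation Grubbs catalyst RuCl2(=CHPh)(H2IMes)(PCy3), CH2Cl2, 40 °C) should then install the (E)-aryl alkene and give 6.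

Step 3. The electron-rich epoxy alcohol may be opened or decomposed on titanium during reaction and work-up, with loss of material and of enantiomeric purity. The fallback sets out from 3 and comes back at 5, replacing steps 3 and 4. Alcohol 3 is silylated (TBSCl, imidazole) to the bis-silyl ether F4. This is epoxidised with a dioxirane generated from the enantiomer of the fructose-derived Shi ketone (made from L-sorbose), using KHSO5 (as 2KHSO5·KHSO4·K2SO4), K2CO3, MeCN/CH2(OMe)2/H2O, 0 °C. That should give the (2S,3S)-epoxide 5 directly, without a Lewis acidic metal.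

Further compounds
F1 | step 7 | (1R)-3-hydroxy-1-(4-hydroxy-3,5-dimethoxyphenyl)-1-{[(E)-3-(4-hydroxy-3,5-dimethoxyphenyl)prop-2-en-1-yl]oxy}propan-2-one | OCC(=O)[C@H](OC/C=C/c1cc(OC)c(O)c(OC)c1)c1cc(OC)c(O)c(OC)c1
F2 | step 5 | (2S,3R)-3-(allyloxy)-1-(tert-butyldimethylsilyloxy)-3-[4-(tert-butyldimethylsilyloxy)-3,5-dimethoxyphenyl]propan-2-ol | CC(C)(C)[Si](C)(C)OC[C@H](O)[C@H](OCC=C)c1cc(OC)c(O[Si](C)(C)C(C)(C)C)c(OC)c1
F3 | step 5 | tert-butyl(4-ethenyl-2,6-dimethoxyphenoxy)dimethylsilane | C=Cc1cc(OC)c(O[Si](C)(C)C(C)(C)C)c(OC)c1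
F4 | step 3 | tert-butyl{[(E)-3-[4-(tert-butyldimethylsilyloxy)-3,5-dimethoxyphenyl]prop-2-en-1-yl]oxy}dimethylsilane | CC(C)(C)[Si](C)(C)OC/C=C/c1cc(OC)c(O[Si](C)(C)C(C)(C)C)c(OC)c1
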